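The plan rests on ring B (C5–C10). Its methyls on C8 and C10, oxygens on C6 and C7, and sp2 C9 match 2,6-dimethyl-1,4-benzoquinone, whose carbonyls become C6 and C9. C1–C4, ending in the gem-dimethyl C4, is the carbon chain of mesityl oxide.
Endgame disconnections: C13=C14 (Horner–Wadsworth–Emmons on a C13 methyl ketone), C7–O (Mitsunobu inversion of a 7β-ol with isovaleric acid), C7 oxygen plus C8=C9 (oxidative allylic transposition of a C9 tertiary carbinol), and C9–C11 (organocerium addition to the C9 ketone).
Core adjustments: the C6 ketone is reduced to the axial 6β-ol, the C2 oxygen left by the diene is deleted through its tosylhydrazone, and C5 is epimerised from cis to trans.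
Key disconnection: C1–C10 and C4–C5 by a catalytic enantioselective Diels–Alder reaction. Ring B is bought as the quinone, and ring A is the only ring formed (step 2).

Key step: step 2

Assumption: the (R)-diphenylprolinol-derived catalyst is taken to expose the quinone face that leads to (10S)-5, by analogy with dienophiles bound through an α-C–H···O contact; the sign is checked on 5, and if it is opposite the (S)-diphenylprolinol-derived catalyst is used with nothing else changed.
Numbering: labdane numbering is used for every bicyclic compound (ring A = C1–C5 and C10, ring B = C5–C10). β is the face of the C10 methyl group. The C14 core (4,4,8,10-tetramethyldecalin) is named as 11-nordrimane.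

Step 1
Reactants: 1 mesityl oxide (4-methylpent-3-en-2-one)
Product: 3 4-methyl-2-(triisopropylsilyloxy)penta-1,3-diene, via lithium dienolate 2 (not isolated)
Conditions: LiN(i-Pr)2, THF, −78 °C; i-Pr3SiOSO2CF3, −78 → 0 °C
Reagents that add atoms: triisopropylsilyl trifluoromethanesulfonate, CC(C)[Si](OS(=O)(=O)C(F)(F)F)(C(C)C)C(C)C
Why: Kinetic deprotonation of the enone at its α′ methyl group by the hindered lithium amide gives the cross-conjugated dienolate, and O-silylation with the silyl triflate (silyl enol ether formation) delivers the 2-silyloxydiene without touching the γ-methyl groups; no stereocentre is formed.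

Step 2
Reactants: 3 4-methyl-2-(triisopropylsilyloxy)penta-1,3-diene; 4 2,6-dimethyl-1,4-benzoquinone
Product: 5 (5R,10S)-2-(triisopropylsilyloxy)-11-nor-5β-drima-2,7-diene-6,9-dione (cis-fused, 5-H and the C10 methyl both β)
Conditions: (R)-3,3-diphenyl-1-(2-methylphenyl)tetrahydro-1H,3H-pyrrolo[1,2-c][1,3,2]oxazaborole (24 mol %), HN(SO2CF3)2 (20 mol %), CH2Cl2, −78 → −30 °C
Reagents that add atoms: none
Why: The boron of the N-protonated oxazaborolidine binds the C6 carbonyl oxygen (the carbonyl flanked by two vinylic C–H bonds, whereas the C9 carbonyl is screened by its two methyl-bearing neighbours), and a C5–H···O contact to the catalyst ring oxygen fixes the complex and makes C10 the most electrophilic carbon. The CH2 terminus of 3 (C1, largest HOMO coefficient of a 2-silyloxydiene) bonds to C10 ahead of C4–C5 in a strongly asynchronous [4+2] cycloaddition that may shade into a Mukaiyama–Michael addition followed by collapse of the silyloxyallyl cation onto the boron enolate; the closest known reaction types are the oxazaborolidinium-catalysed enantioselective Diels–Alder reaction of 2,6-disubstituted benzoquinones with 2-silyloxybutadienes and strong-acid-promoted Diels–Alder reactions of 4,4-disubstituted 2-silyloxydienes. Ring A is closed as a six-membered ring by intermolecular [4+2] annulation across C5=C10 (bonds C1–C10 and C4–C5). C10 is set by the catalyst, whose phenyl group covers one face of the bound quinone so that the diene adds to the open face, and C5 follows from suprafacial addition, which places 5-H cis to the C10 methyl; endo or exo approach has no stereochemical consequence because each diene terminus carries two identical substituents. The step needs regioselectivity, which sterics and electronics secure together (the slim CH2 goes to the methyl-bearing carbon and the CMe2 terminus to the CH carbon, so no vicinal quaternary pair arises), and mono-addition, which is secured because the two C=C bonds of 4 are homotopic and the remaining C7=C8 bond of 5 is no longer part of a quinone.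

Step 3
Reactants: 5 cis-fused adduct
Product: 6 (5S,10S)-2-(triisopropylsilyloxy)-11-nordrima-2,7-diene-6,9-dione (trans-fused, 5α-H)
Conditions: 1,8-diazabicyclo[5.4.0]undec-7-ene (0.3 equiv), toluene, 23 °C, argon
Reagents that add atoms: none
Why: Base-mediated epimerisation through the C5 enolate (5-H is the only ring-fusion proton next to a carbonyl and the quaternary C10 blocks aromatisation) should drain 5 into the trans-fused isomer by reprotonation on the α face, anti to the C10 and C4β methyl groups, while the intact silyl enol ether keeps C2 masked so that no retro-Michael cleavage of C4–C5 can start.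

Step 4
Reactants: 6 trans-fused ene-dione
Product: 7 6β-hydroxy-2-(triisopropylsilyloxy)-11-nordrima-2,7-dien-9-one
Conditions: NaBH4, CeCl3·7H2O, MeOH–CH2Cl2, −78 °C
Reagents that add atoms: none
Why: In this Luche 1,2-reduction the C6 carbonyl (neighbours tertiary C5 and C7–H) is more accessible than the C9 carbonyl (neighbours quaternary C10 and methyl-bearing C8), and hydride has to arrive from the α face because the β face is closed by the syn-axial C10 and C4β methyl groups, which sets the axial 6β-alcohol.

Step 5
Reactants: 7 6β-hydroxy silyl enol ether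
Product: 8 6β-hydroxy-11-nordrim-7-ene-2,9-dione
Conditions: HF·pyridine, THF, 0 °C
Reagents that add atoms: none
Why: Fluoride-assisted protodesilylation of the silyl enol ether unmasks the C2 ketone under non-basic conditions, and because C6 is now a carbinol carbon the C2/C6 relationship can no longer trigger a retro-Michael opening; no stereocentre is touched.

Step 6
Reactants: 8 hydroxy diketone
Product: 9 6β-hydroxy-11-nordrim-7-ene-2,9-dione 2-(p-toluenesulfonylhydrazone)
Conditions: p-MeC6H4SO2NHNH2 (1.05 equiv), EtOH, 23 °C
Reagents that add atoms: p-toluenesulfonyl hydrazide, Cc1ccc(cc1)S(=O)(=O)NN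
Why: Tosylhydrazone condensation is chemoselective for the saturated C2 ketone flanked by two CH2 groups over the conjugated C9 ketone, which is deactivated electronically and shielded by the quaternary C10.

Step 7
Reactants: 9 C2 tosylhydrazone
Product: 10 6β-hydroxy-11-nordrim-7-en-9-one
Conditions: catecholborane (3 equiv), CHCl3, −10 → 0 °C; NaOAc·3H2O, reflux
Reagents that add atoms: none
Why: In this Caglioti-type deoxygenation catecholborane adds hydride to the C=N bond, acetate then induces loss of sulfinate to a diazene that expels N2 and leaves CH2 at C2, and the cyclic s-trans enone is not reduced by this borane under these conditions.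

Step 8
Reactants: 10 6β-hydroxy-11-nordrim-7-en-9-one; 11 2-(2-bromoethyl)-2-methyl-1,3-dioxolane
Product: 14 13,13-ethylenedioxy-14,15-dinorlabd-7-ene-6β,9β-diol (side chain 9α), via Grignard reagent 12 (not isolated), via organocerium reagent 13 (not isolated)
Conditions: 11 (3.5 equiv), Mg, THF, 25 °C; CeCl3 (anhydrous), THF, −78 °C; then 10, −78 → 0 °C; aq NH4Cl
Reagents that add atoms: none
Why: The weakly basic, oxophilic organocerium reagent undergoes 1,2-addition to the hindered enone without reduction, enolisation or conjugate addition (the first equivalent only deprotonates the 6-OH) and attacks C9 from the α face anti to the axial C10 methyl, setting a 9β-carbinol that is erased again in step 10.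

Step 9
Reactants: 14 6β,9β-diol
Product: 15 6β-acetoxy-13,13-ethylenedioxy-14,15-dinorlabd-7-en-9β-ol
Conditions: Ac2O, 4-(dimethylamino)pyridine (cat.), pyridine, 23 °C
Reagents that add atoms: acetic anhydride, CC(=O)OC(C)=O
Why: Nucleophile-catalysed acylation takes place at the secondary allylic 6β-hydroxyl, whereas the tertiary 9-hydroxyl next to the quaternary C10 is too hindered to react, so the final C6 ester also serves as the protecting group for the oxidation that follows.

Step 10
Reactants: 15 tertiary allylic alcohol
Product: 16 6β-acetoxy-13,13-ethylenedioxy-14,15-dinorlabd-8-en-7-one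
Conditions: pyridinium chlorochromate [C5H5NH][CrO3Cl] (3 equiv), 4 Å molecular sieves, CH2Cl2, 23 °C
Reagents that add atoms: pyridinium chlorochromate (oxygen on C7), [O-][Cr](=O)(=O)Cl.c1cc[nH+]cc1
Why: In the Babler–Dauben oxidative transposition the chromate ester of the tertiary allylic alcohol undergoes a [3,3] shift that carries oxygen to C7, and oxidation by hexavalent chromium then gives the enone, which moves the alkene into the tetrasubstituted C8=C9 position of the target and removes the C9 stereocentre.

Step 11
Reactants: 16 6β-acetoxy enone
Product: 17 6β-acetoxy-13,13-ethylenedioxy-14,15-dinorlabd-8-en-7β-ol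
Conditions: NaBH4, CeCl3·7H2O, MeOH, −78 → −40 °C
Reagents that add atoms: none
Why: Luche 1,2-reduction delivers hydride axially from the α face, anti to the axial 6β-acetoxy group (steric and Felkin–Anh polar control), which sets the pseudo-equatorial 7β-alcohol, and the low temperature and non-basic medium should hold back acetyl migration from O6 to O7.

Step 12
Reactants: 17 7β-alcohol; 18 isovaleric acid (3-methylbutanoic acid)
Product: 19 6β-acetoxy-13,13-ethylenedioxy-7α-(3-methylbutanoyloxy)-14,15-dinorlabd-8-ene
Conditions: 18, PPh3, diisopropyl azodicarboxylate, toluene, 0 → 23 °C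
Reagents that add atoms: none
Why: Mitsunobu esterification displaces the allylic 7β-oxyphosphonium group by isovalerate with inversion along the axial α trajectory, which sets the 7α-ester trans-diaxial to the 6β-acetate; the SN2′ site C9 would become quaternary, and the cis 6β-acetate cannot reach the rear side of C7.

Step 13
Reactants: 19 diester ketal
Product: 20 6β-acetoxy-7α-(3-methylbutanoyloxy)-14,15-dinorlabd-8-en-13-one
Conditions: pyridinium p-toluenesulfonate (cat.), acetone–H2O, 50 °C
Reagents that add atoms: water, O
Why: Mild acid-catalysed ketal hydrolysis frees the C13 methyl ketone at an acidity too low to ionise the C7 allylic ester, whose cation is further disfavoured by the adjacent C6 acetoxy group.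

Step 14
Reactants: 20 methyl ketone; 21 allyl diethylphosphonoacetate
Product: 23 allyl 6β-acetoxy-7α-(3-methylbutanoyloxy)labda-8,13E-dien-15-oate, via sodium phosphonate anion 22 (not isolated)
Conditions: 21 (3.0 equiv), NaH (2.8 equiv), THF, 0 °C; then 20, 23 → 45 °C
Reagents that add atoms: none
Why: Horner–Wadsworth–Emmons olefination of the methyl ketone with the stabilised phosphonate anion should favour the E-enoate, which places the ester trans to the larger C12 chain (any Z isomer is removed by chromatography), and the slight deficit of base protects the two ester groups.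

Step 15
Reactants: 23 allyl ester
Product: 24 6β-acetoxy-7α-(3-methylbutanoyloxy)labda-8,13E-dien-15-oic acid, (5S,6S,7S,10S), CNP0328312.2
Conditions: Pd(PPh3)4 (5 mol %), morpholine, THF, 23 °C; dilute citric acid work-up
Reagents that add atoms: none
Why: Tsuji–Trost deallylation with zerovalent palladium ionises only the unhindered allyl ester and transfers the allyl group to morpholine, whereas the C7 isovalerate sits on a tetrasubstituted alkene that cannot bind the metal readily, and the acetate and isovalerate are inert to these neutral conditions.

Compound list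
1 | mesityl oxide | CC(=O)C=C(C)C | starting material
2 | lithium dienolate of mesityl oxide | C=C([O-])C=C(C)C.[Li+] | intermediate
3 | 4-methyl-2-(triisopropylsilyloxy)penta-1,3-diene | C=C(O[Si](C(C)C)(C(C)C)C(C)C)C=C(C)C | intermediate
4 | 2,6-dimethyl-1,4-benzoquinone | CC1=CC(=O)C=C(C)C1=O | starting material
5 | (5R,10S)-2-(triisopropylsilyloxy)-11-nor-5β-drima-2,7-diene-6,9-dione (cis-fused) | O=C1C=C(C)C(=O)[C@@]2(C)CC(O[Si](C(C)C)(C(C)C)C(C)C)=CC(C)(C)[C@@H]12 | intermediate
6 | (5S,10S)-2-(triisopropylsilyloxy)-11-nordrima-2,7-diene-6,9-dione (trans-fused) | O=C1C=C(C)C(=O)[C@@]2(C)CC(O[Si](C(C)C)(C(C)C)C(C)C)=CC(C)(C)[C@H]12 | intermediate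
7 | 6β-hydroxy-2-(triisopropylsilyloxy)-11-nordrima-2,7-dien-9-one | O[C@@H]1C=C(C)C(=O)[C@@]2(C)CC(O[Si](C(C)C)(C(C)C)C(C)C)=CC(C)(C)[C@H]12 | intermediate
8 | 6β-hydroxy-11-nordrim-7-ene-2,9-dione | O[C@@H]1C=C(C)C(=O)[C@@]2(C)CC(=O)CC(C)(C)[C@H]12 | intermediate
9 | 6β-hydroxy-11-nordrim-7-ene-2,9-dione 2-(p-toluenesulfonylhydrazone) | O[C@@H]1C=C(C)C(=O)[C@@]2(C)CC(=NNS(=O)(=O)c3ccc(C)cc3)CC(C)(C)[C@H]12 | intermediate
10 | 6β-hydroxy-11-nordrim-7-en-9-one | O[C@@H]1C=C(C)C(=O)[C@@]2(C)CCCC(C)(C)[C@H]12 | intermediate
11 | 2-(2-bromoethyl)-2-methyl-1,3-dioxolane | CC1(CCBr)OCCO1 | starting material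
12 | 2-(2-methyl-1,3-dioxolan-2-yl)ethylmagnesium bromide | CC1(CC[Mg]Br)OCCO1 | intermediate
13 | dichloro[2-(2-methyl-1,3-dioxolan-2-yl)ethyl]cerium | CC1(CC[Ce](Cl)Cl)OCCO1 | intermediate
14 | 13,13-ethylenedioxy-14,15-dinorlabd-7-ene-6β,9β-diol | O[C@@H]1C=C(C)[C@@](O)(CCC3(C)OCCO3)[C@@]2(C)CCCC(C)(C)[C@H]12 | intermediate
15 | 6β-acetoxy-13,13-ethylenedioxy-14,15-dinorlabd-7-en-9β-ol | CC(=O)O[C@@H]1C=C(C)[C@@](O)(CCC3(C)OCCO3)[C@@]2(C)CCCC(C)(C)[C@H]12 | intermediate
16 | 6β-acetoxy-13,13-ethylenedioxy-14,15-dinorlabd-8-en-7-one | CC(=O)O[C@@H]1C(=O)C(C)=C(CCC3(C)OCCO3)[C@@]2(C)CCCC(C)(C)[C@H]12 | intermediate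
17 | 6β-acetoxy-13,13-ethylenedioxy-14,15-dinorlabd-8-en-7β-ol | CC(=O)O[C@@H]1[C@H](O)C(C)=C(CCC3(C)OCCO3)[C@@]2(C)CCCC(C)(C)[C@H]12 | intermediate
18 | isovaleric acid | CC(C)CC(=O)O | starting material
19 | 6β-acetoxy-13,13-ethylenedioxy-7α-(3-methylbutanoyloxy)-14,15-dinorlabd-8-ene | CC(=O)O[C@@H]1[C@@H](OC(=O)CC(C)C)C(C)=C(CCC3(C)OCCO3)[C@@]2(C)CCCC(C)(C)[C@H]12 | intermediate
20 | 6β-acetoxy-7α-(3-methylbutanoyloxy)-14,15-dinorlabd-8-en-13-one | CC(=O)O[C@@H]1[C@@H](OC(=O)CC(C)C)C(C)=C(CCC(C)=O)[C@@]2(C)CCCC(C)(C)[C@H]12 | intermediate
21 | allyl diethylphosphonoacetate | C=CCOC(=O)CP(=O)(OCC)OCC | starting material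
22 | sodium salt of allyl diethylphosphonoacetate | [Na+].CCOP(=O)(OCC)[CH-]C(=O)OCC=C | intermediate
23 | allyl 6β-acetoxy-7α-(3-methylbutanoyloxy)labda-8,13E-dien-15-oate | CC(=O)O[C@@H]1[C@@H](OC(=O)CC(C)C)C(C)=C(CC/C(C)=C/C(=O)OCC=C)[C@@]2(C)CCCC(C)(C)[C@H]12 | intermediate
24 | 6β-acetoxy-7α-(3-methylbutanoyloxy)labda-8,13E-dien-15-oic acid (CNP0328312.2) | CC(=O)O[C@@H]1[C@@H](OC(=O)CC(C)C)C(C)=C(CC/C(C)=C/C(=O)O)[C@@]2(C)CCCC(C)(C)[C@H]12 | target

Total step count: 15. Longest linear sequence: 15 steps (1 → 24); compounds 4, 11, 18 and 21 are purchased.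

Steps most likely to fail

**Step 2.**
- What may go wrong: the methyl group on C4 that points inward penalises the s-cis conformer of the diene. Ring closure may therefore lag behind the first C–C bond, the acid may protodesilylate the diene, and the higher temperature needed may erode facial selectivity.
- Fallback (sets out from 3 and 4, returns at 5): the two bonds are made in two separate operations.
- The same catalyst is used at −78 °C only for the enantioselective Mukaiyama–Michael addition of C1 of 3 to C10 of 4. Mild aqueous acid work-up then gives (6S)-2,6-dimethyl-6-(4-methyl-2-oxopent-3-en-1-yl)cyclohex-2-ene-1,4-dione F1.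
- Treatment of F1 with i-Pr3SiOSO2CF3 and NEt3 in CH2Cl2 closes C4–C5 by an intramolecular Mukaiyama–Michael addition of the C5 silyl dienol ether onto the silyl-activated β,β-dimethyl enone.
- The new C2 enolate is trapped irreversibly as its triisopropylsilyl ether, which is 5. Any trans isomer formed at this point is 6 and is equally useful.

**Step 3.**
- What may go wrong: ring B of the ene-dione is nearly flat, so the equilibrium may not lie far enough on the trans side. Prolonged exposure to base invites γ-deprotonation at the C8 methyl group and air oxidation of the enolate.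
- Fallback (sets out from 5, returns at 6): thermodynamic control is replaced by kinetic protonation.
- Kinetic α′-deprotonation of 5 with KN(SiMe3)2 in the presence of Me3SiCl (THF, −78 °C) traps the C5 enolate as (10S)-6-(trimethylsilyloxy)-2-(triisopropylsilyloxy)-11-nordrima-2,5,7-trien-9-one F2.
- One equivalent of Bu4NF buffered with acetic acid at −78 °C then releases the enolate. It is protonated on the α face, away from the C10 and C4β methyl groups, to give 6. The bulkier C2 silyl enol ether survives.

**Step 12.**
- What may go wrong: displacement at the hindered allylic C7 may be slow. That leaves room for elimination toward a diene, allylic scrambling, or acetyl migration in the cis 6β-acetoxy-7β-ol.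
- Fallback (sets out from 15, returns at 19, bypassing 16 and 17; no compound outside the list is made, F0): 15 is ionised at 0 °C in anhydrous isovaleric acid 18 containing isovaleric anhydride and catalytic Sc(OSO2CF3)3.
- The tertiary C9 hydroxyl leaves and the 6β-acetoxy group bridges C7 on the β face. Isovalerate then opens the bridged allyl cation at C7 from the α face (Prévost-type trans-diaxial opening with allylic transposition).

Further compounds
F1 | step 2 | (6S)-2,6-dimethyl-6-(4-methyl-2-oxopent-3-en-1-yl)cyclohex-2-ene-1,4-dione | O=C1C=C(C)C(=O)[C@@](C)(CC(=O)C=C(C)C)C1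
F2 | step 3 | (10S)-6-(trimethylsilyloxy)-2-(triisopropylsilyloxy)-11-nordrima-2,5,7-trien-9-one | C[Si](C)(C)OC1=C2C(C)(C)C=C(O[Si](C(C)C)(C(C)C)C(C)C)C[C@]2(C)C(=O)C(C)=C1
F0 | step 12 | none | none
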